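**Strategy.** Ring A is assembled rather than substituted. Four adjacent ring A atoms, C6 (OMe), C5 (prenyl), C4 (oxygen) and C3 (H), already exist as the conjugated diene made from 2-prenylcyclohexane-1,3-dione by O-methylation and enol silylation. The remaining atoms, C1 and C2, come from an aryl bromoethynyl ketone that carries ring B. Disconnecting C6–C1 and C3–C2 therefore leads to these two partners. A single thermal operation, [4+2] addition then cycloreversion with loss of ethylene, closes ring A with every substituent in place and leaves bromine at C2 for the final hydroxyl.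

Key step: step 7

Remark on the chemistry: the enol oxygen is carried as a tert-butyldimethylsilyl ether, which should survive isolation of the diene and of the arene better than a trimethylsilyl ether and is still cleaved by hydroxide in the last step. Intermediate 13 is racemic (one enantiomer is drawn) and its two bridgehead centres vanish on aromatisation.

**Route**

Step 1
Reactants: 1 cyclohexane-1,3-dione; 2 1-bromo-3-methylbut-2-ene (prenyl bromide)
Product: 3 2-(3-methylbut-2-enyl)cyclohexane-1,3-dione
Conditions: KOH (1 equiv), H2O, 0 °C → rt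
Reagents that add atoms: none
Why: Enolate C-alkylation: in water the oxygen atoms of the dione enolate are hydrogen-bonded, so the allylic bromide should be attacked mainly by C2 in an SN2 reaction, the usual way to 2-allyl-type cyclohexane-1,3-diones.

Step 2
Reactants: 3 2-(3-methylbut-2-enyl)cyclohexane-1,3-dione
Product: 4 3-methoxy-2-(3-methylbut-2-enyl)cyclohex-2-en-1-one
Conditions: Me2SO4, K2CO3, acetone, reflux
Reagents that add atoms: dimethyl sulfate, COS(=O)(=O)OC
Why: Williamson-type O-alkylation of the dione enolate by the hard electrophile Me2SO4 should give the vinylogous methyl ester, and because 3 is symmetric only one enol ether can arise.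

Step 3
Reactants: 4 3-methoxy-2-(3-methylbut-2-enyl)cyclohex-2-en-1-one
Product: 6 2-(tert-butyldimethylsilyloxy)-4-methoxy-3-(3-methylbut-2-enyl)cyclohexa-1,3-diene, via lithium dienolate 5 (not isolated)
Conditions: LiN(iPr)2, THF, −78 °C; then tBuMe2SiCl, DMPU, −78 °C → rt
Reagents that add atoms: tert-butyldimethylsilyl chloride, CC(C)(C)[Si](C)(C)Cl
Why: Kinetic enolisation of a vinylogous ester with LiN(iPr)2 takes the alpha-prime proton at C6 (as in Stork–Danheiser chemistry), and O-silylation of the cross-conjugated lithium dienolate (silyl enol ether formation) should give the 2-silyloxy diene with the prenyl group untouched.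

Step 4
Reactants: 7 vanillic acid (4-hydroxy-3-methoxybenzoic acid)
Product: 8 4-(2,2-dimethylpropanoyloxy)-3-methoxybenzoic acid
Conditions: tBuCOCl, NaOH, H2O/THF, 0 °C; then aq. HCl
Reagents that add atoms: pivaloyl chloride, CC(C)(C)C(=O)Cl
Why: Schotten–Baumann acylation: in the dianion the phenoxide is far more nucleophilic than the carboxylate, and any mixed anhydride formed at the acid is hydrolysed again on work-up, leaving the hindered aryl pivalate.

Step 5
Reactants: 8 4-(2,2-dimethylpropanoyloxy)-3-methoxybenzoic acid; 9 bis(trimethylsilyl)acetylene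
Product: 11 2-methoxy-4-[3-(trimethylsilyl)prop-2-ynoyl]phenyl 2,2-dimethylpropanoate, via acid chloride 10 (not isolated)
Conditions: (COCl)2, cat. DMF, CH2Cl2, 0 °C → rt, evaporate; then 9, AlCl3, CH2Cl2, 0 °C; cold dilute HCl quench
Reagents that add atoms: none
Why: Acid chloride formation through the Vilsmeier-type chloroiminium species is followed by Friedel–Crafts-type ipso-substitution of one C–Si bond of the bis-silyl alkyne by the acylium ion (beta-silyl-stabilised vinyl cation); the ynone formed is deactivated so the second silyl group should stay, and the pivalate keeps ring B too electron-poor for self-acylation.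

Step 6
Reactants: 11 2-methoxy-4-[3-(trimethylsilyl)prop-2-ynoyl]phenyl 2,2-dimethylpropanoate
Product: 12 4-(3-bromoprop-2-ynoyl)-2-methoxyphenyl 2,2-dimethylpropanoate
Conditions: NBS, AgNO3 (10 mol %), acetone, rt, dark; aqueous work-up
Reagents that add atoms: N-bromosuccinimide, O=C1CCC(=O)N1Br
Why: Silver-catalysed desilylative halogenation: AgNO3 turns the C(sp)–Si bond into a silver acetylide that NBS brominates, a standard conversion of silylalkynes (ynones included) into 1-bromoalkynes that should leave ketone, ester and aryl ether alone.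

Step 7
Reactants: 6 2-(tert-butyldimethylsilyloxy)-4-methoxy-3-(3-methylbut-2-enyl)cyclohexa-1,3-diene; 12 4-(3-bromoprop-2-ynoyl)-2-methoxyphenyl 2,2-dimethylpropanoate
Product: 14 4-[2-bromo-4-(tert-butyldimethylsilyloxy)-6-methoxy-5-(3-methylbut-2-enyl)benzoyl]-2-methoxyphenyl 2,2-dimethylpropanoate, via bicyclo[2.2.2]octadiene adduct 13 (not isolated)
Conditions: toluene, Ar, 60 °C; then 140 °C (sealed tube)
Reagents that add atoms: none
Why: The electron-rich diene, with a terminal OMe donor and an internal silyloxy donor, and the electron-poor bromoalkynyl ketone should combine in a single-step, asynchronous normal-electron-demand [4+2] cycloaddition; the closest known reaction is the Alder–Rickert arene synthesis from 2-silyloxycyclohexa-1,3-dienes and acetylenic ketones or esters. Ring A is closed intermolecularly as the new six-membered ring of bicycle 13 by suprafacial formation of the C3–C2 and C6–C1 bonds, and further heating drives a retro-[4+2] that expels the CH2–CH2 bridge as ethylene, made irreversible by aromatisation and loss of a gas. The only stereocentres formed are the two bridgeheads of racemic 13, which are tied to each other by the bicycle and are erased on aromatisation, so no stereocontrol is needed. The selectivity required is regiochemical: both donors put the largest HOMO coefficient on the CH terminus of the diene, which should bond to the bromine-bearing beta carbon of the ynone (largest LUMO coefficient), so that the aroyl carbon ends up next to the OMe carbon and bromine next to C3–H. In 13 the OMe group sits on a bridgehead carrying a single oxygen and has no elimination pathway, the prenyl alkene is an unactivated bystander, and the aryl silyl ether and pivalate should tolerate neutral, anhydrous heating.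

Step 8
Reactants: 14 4-[2-bromo-4-(tert-butyldimethylsilyloxy)-6-methoxy-5-(3-methylbut-2-enyl)benzoyl]-2-methoxyphenyl 2,2-dimethylpropanoate
Product: 16 [2,4-dihydroxy-6-methoxy-5-(3-methylbut-2-enyl)phenyl](4-hydroxy-3-methoxyphenyl)methanone, via dihydroxy bromide 15 (not isolated)
Conditions: KOH (excess), degassed DMSO/H2O (1:1), Ar, rt; then CuI (copper iodide, 10 mol %), 1,10-phenanthroline (20 mol %), 100–110 °C; aq. HCl to pH 4
Reagents that add atoms: potassium hydroxide, [K+].[OH-]
Why: Hydroxide should first remove the aryl silyl ether and the aryl pivalate at room temperature, and Ullmann-type copper-catalysed hydroxylation of the aryl bromide, helped by the chelating ortho ketone, then puts the oxygen on C2; acidification releases the triphenol with the prenyl alkene and both methyl ethers unaffected.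

**Compound list**

1 | cyclohexane-1,3-dione | O=C1CCCC(=O)C1 | starting material
2 | 1-bromo-3-methylbut-2-ene (prenyl bromide) | CC(C)=CCBr | starting material
3 | 2-(3-methylbut-2-enyl)cyclohexane-1,3-dione | O=C1CCCC(=O)C1CC=C(C)C | intermediate
4 | 3-methoxy-2-(3-methylbut-2-enyl)cyclohex-2-en-1-one | COC1=C(CC=C(C)C)C(=O)CCC1 | intermediate
5 | lithium 4-methoxy-3-(3-methylbut-2-enyl)cyclohexa-1,3-dien-2-olate | COC1=C(CC=C(C)C)C([O-])=CCC1.[Li+] | intermediate
6 | 2-(tert-butyldimethylsilyloxy)-4-methoxy-3-(3-methylbut-2-enyl)cyclohexa-1,3-diene | COC1=C(CC=C(C)C)C(O[Si](C)(C)C(C)(C)C)=CCC1 | intermediate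
7 | vanillic acid | COc1cc(C(=O)O)ccc1O | starting material
8 | 4-(2,2-dimethylpropanoyloxy)-3-methoxybenzoic acid | COc1cc(C(=O)O)ccc1OC(=O)C(C)(C)C | intermediate
9 | bis(trimethylsilyl)acetylene | C[Si](C)(C)C#C[Si](C)(C)C | starting material
10 | 4-(chlorocarbonyl)-2-methoxyphenyl 2,2-dimethylpropanoate | COc1cc(C(=O)Cl)ccc1OC(=O)C(C)(C)C | intermediate
11 | 2-methoxy-4-[3-(trimethylsilyl)prop-2-ynoyl]phenyl 2,2-dimethylpropanoate | COc1cc(C(=O)C#C[Si](C)(C)C)ccc1OC(=O)C(C)(C)C | intermediate
12 | 4-(3-bromoprop-2-ynoyl)-2-methoxyphenyl 2,2-dimethylpropanoate | COc1cc(C(=O)C#CBr)ccc1OC(=O)C(C)(C)C | intermediate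
13 | 4-{[3-bromo-5-(tert-butyldimethylsilyloxy)-1-methoxy-6-(3-methylbut-2-enyl)bicyclo[2.2.2]octa-2,5-dien-2-yl]carbonyl}-2-methoxyphenyl 2,2-dimethylpropanoate (racemic) | CO[C@]12CC[C@H](C(Br)=C1C(=O)c1ccc(OC(=O)C(C)(C)C)c(OC)c1)C(O[Si](C)(C)C(C)(C)C)=C2CC=C(C)C | intermediate
14 | 4-[2-bromo-4-(tert-butyldimethylsilyloxy)-6-methoxy-5-(3-methylbut-2-enyl)benzoyl]-2-methoxyphenyl 2,2-dimethylpropanoate | COc1cc(C(=O)c2c(Br)cc(O[Si](C)(C)C(C)(C)C)c(CC=C(C)C)c2OC)ccc1OC(=O)C(C)(C)C | intermediate
15 | [2-bromo-4-hydroxy-6-methoxy-5-(3-methylbut-2-enyl)phenyl](4-hydroxy-3-methoxyphenyl)methanone (dipotassium salt in the flask) | COc1cc(C(=O)c2c(Br)cc(O)c(CC=C(C)C)c2OC)ccc1O | intermediate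
16 | [2,4-dihydroxy-6-methoxy-5-(3-methylbut-2-enyl)phenyl](4-hydroxy-3-methoxyphenyl)methanone | COc1cc(C(=O)c2c(O)cc(O)c(CC=C(C)C)c2OC)ccc1O | target

**Step count and risks**

Total steps: 8. Longest linear sequence: 5 steps (1 → 3 → 4 → 6 → 14 → 16, or 7 → 8 → 11 → 12 → 14 → 16).

Steps most likely to fail:

1. Step 7. The nucleophilic silyl dienol ether may add to the bromoynone stepwise (Mukaiyama–Michael fashion) and then lose bromide or the silyl group instead of closing the ring. The bromoalkyne may also decompose before it is consumed. Fallback, setting out from 4 (through its lithium dienolate 5) and 12 and rejoining at 15: 5 is quenched with Ac2O instead of the silyl chloride to give 4-methoxy-3-(3-methylbut-2-enyl)cyclohexa-1,3-dien-2-yl acetate F1. This is a neutral Birch-type 1-methoxydiene that cannot act as a silyl enol ether nucleophile and should react only by concerted cycloaddition. Heating F1 with 12 in xylenes at 140 °C should give, through the racemic adduct 4-{[5-acetoxy-3-bromo-1-methoxy-6-(3-methylbut-2-enyl)bicyclo[2.2.2]octa-2,5-dien-2-yl]carbonyl}-2-methoxyphenyl 2,2-dimethylpropanoate F2 formed in the flask, the arene 4-[4-acetoxy-2-bromo-6-methoxy-5-(3-methylbut-2-enyl)benzoyl]-2-methoxyphenyl 2,2-dimethylpropanoate F3. The regiochemistry is set in the same sense by the terminal OMe group. KOH under the conditions of step 8 should cleave both esters of F3 to 15, which is hydroxylated to 16 as in the main route.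

2. Step 8. Activation of the C–Br bond may be slow once the substrate is an electron-rich bis-phenoxide. Phenoxide O-arylation (diaryl ether formation), hydrodebromination and base-induced degradation of the polyphenolic ketone at 100 °C may compete. Fallback, setting out from 14 and rejoining at 16: Miyaura borylation (B2pin2, PdCl2(dppf), KOAc, dioxane, 85 °C) should give 4-[4-(tert-butyldimethylsilyloxy)-6-methoxy-5-(3-methylbut-2-enyl)-2-(4,4,5,5-tetramethyl-1,3,2-dioxaborolan-2-yl)benzoyl]-2-methoxyphenyl 2,2-dimethylpropanoate F4. Mild oxidation with NaBO3·4H2O in THF/H2O at rt should give 4-[4-(tert-butyldimethylsilyloxy)-2-hydroxy-6-methoxy-5-(3-methylbut-2-enyl)benzoyl]-2-methoxyphenyl 2,2-dimethylpropanoate F5. KOH in MeOH/H2O at rt, then dilute HCl, should cleave the silyl ether and the pivalate to 16.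

3. Step 1. O-alkylation and a second C-alkylation of the ambident dione enolate compete with the wanted mono-C-prenylation. Fallback, setting out from 2 and commercial 1,3-dimethoxybenzene and rejoining at 3: ortho-lithiation of 1,3-dimethoxybenzene between its two methoxy groups (n-BuLi, THF, 0 °C → rt) and alkylation with 2 should give 1,3-dimethoxy-2-(3-methylbut-2-enyl)benzene F6. Birch reduction (Li, NH3, tBuOH, THF, −78 °C) should give 1,5-dimethoxy-6-(3-methylbut-2-enyl)cyclohexa-1,4-diene F7. Mild hydrolysis of both enol ethers (1 M HCl, THF, rt) should give 3.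

**Further compounds**

F1 | step 7 | 4-methoxy-3-(3-methylbut-2-enyl)cyclohexa-1,3-dien-2-yl acetate | COC1=C(CC=C(C)C)C(OC(C)=O)=CCC1
F2 | step 7 | 4-{[5-acetoxy-3-bromo-1-methoxy-6-(3-methylbut-2-enyl)bicyclo[2.2.2]octa-2,5-dien-2-yl]carbonyl}-2-methoxyphenyl 2,2-dimethylpropanoate (racemic) | CO[C@]12CC[C@H](C(Br)=C1C(=O)c1ccc(OC(=O)C(C)(C)C)c(OC)c1)C(OC(C)=O)=C2CC=C(C)C
F3 | step 7 | 4-[4-acetoxy-2-bromo-6-methoxy-5-(3-methylbut-2-enyl)benzoyl]-2-methoxyphenyl 2,2-dimethylpropanoate | COc1cc(C(=O)c2c(Br)cc(OC(C)=O)c(CC=C(C)C)c2OC)ccc1OC(=O)C(C)(C)C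
F4 | step 8 | 4-[4-(tert-butyldimethylsilyloxy)-6-methoxy-5-(3-methylbut-2-enyl)-2-(4,4,5,5-tetramethyl-1,3,2-dioxaborolan-2-yl)benzoyl]-2-methoxyphenyl 2,2-dimethylpropanoate | COc1cc(C(=O)c2c(B3OC(C)(C)C(C)(C)O3)cc(O[Si](C)(C)C(C)(C)C)c(CC=C(C)C)c2OC)ccc1OC(=O)C(C)(C)C
F5 | step 8 | 4-[4-(tert-butyldimethylsilyloxy)-2-hydroxy-6-methoxy-5-(3-methylbut-2-enyl)benzoyl]-2-methoxyphenyl 2,2-dimethylpropanoate | COc1cc(C(=O)c2c(O)cc(O[Si](C)(C)C(C)(C)C)c(CC=C(C)C)c2OC)ccc1OC(=O)C(C)(C)C
F6 | step 1 | 1,3-dimethoxy-2-(3-methylbut-2-enyl)benzene | COc1cccc(OC)c1CC=C(C)C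
F7 | step 1 | 1,5-dimethoxy-6-(3-methylbut-2-enyl)cyclohexa-1,4-diene | COC1=CCC=C(OC)C1CC=C(C)C
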